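**Retrosynthetic overview**

- Target ⇐ its 3,7,4'-tri-O-benzyl ether (hydrogenolysis last) ⇐ the C3 acyl sultam (CH2OH by reductive release of the auxiliary).
- Dihydrofuran ring: C3–C3a and C2–O1 are both made in one phenoxyl-radical cross-coupling, as in flavonolignan biosynthesis. The C8 radical of an N-feruloyl bornane-10,2-sultam joins C2' of a flavonol 3'-O radical, and the p-quinone methide then closes 5-exo. The sultam sets C3; the trans closure sets C2.
- Flavonol partner: 3,7,4'-tri-O-benzylquercetin, one step from quercetin. Only 3'-OH is oxidisable and 4'-O is blocked, so benzodioxane formation and C5' coupling are shut off.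
- Ring order: rings A, C and B are bought as quercetin; the only ring formed is the dihydrofuran ring (step 3).

Assumption: the target is taken exactly as drawn (2,3-dehydroisosilychristin, (2R,3S) = 2,3-trans); (2R)-bornane-10,2-sultam is assumed to direct attack to the C8 re face (the usual Cα-re topicity of its N-enoyl derivatives), and if the first coupling shows the opposite sense the equally available (2S)-sultam is used with nothing else changed.

**Step 1**
Reactants: 1 quercetin
Product: 2 3,7-bis(benzyloxy)-2-[4-(benzyloxy)-3-hydroxyphenyl]-5-hydroxy-4H-chromen-4-one (3,7,4'-tri-O-benzylquercetin)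
Conditions: BnBr (3.3 equiv), K2CO3 (3.5 equiv), DMF, 0 °C → rt, 14 h; chromatography
Reagents that add atoms: benzyl bromide, BrCc1ccccc1
Why: Williamson etherification governed by phenol acidity: 7-OH, 4'-OH and 3-OH alkylate first, 5-OH is locked in its hydrogen bond to C4=O and 3'-OH is the least acidic free phenol, so about three equivalents of BnBr stop at the 3,7,4'-tribenzyl ether; no stereocenter.

**Step 2**
Reactants: 3 (E)-4-acetoxy-3-methoxycinnamic acid; 4 (2R)-bornane-10,2-sultam
Product: 7 (2R)-N-[(E)-3-(4-hydroxy-3-methoxyphenyl)prop-2-enoyl]bornane-10,2-sultam, via O-acetylferuloyl chloride 5 (not isolated), via O-acetyl-N-feruloyl sultam 6 (not isolated)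
Conditions: (COCl)2, cat. DMF, CH2Cl2, 0 °C → rt, evaporate; 4, NaH, toluene/THF, 0 °C → rt; then pyrrolidine (2.5 equiv), 0 °C, 30 min; 1 M HCl work-up, recrystallise
Reagents that add atoms: none
Why: N-acylation of the sodium salt of the sultam by the acyl chloride is the standard entry to N-enoyl bornane-10,2-sultams, and the aryl acetate is then the only acyl group electrophilic enough for fast aminolysis by pyrrolidine, the conjugated, hindered enoyl sultam staying intact; no new stereocenter.

**Step 3**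
Reactants: 2 3,7,4'-tri-O-benzylquercetin; 7 (2R)-N-[(E)-feruloyl]bornane-10,2-sultam
Product: 9 (2R)-N-{[(2R,3R)-7-(benzyloxy)-4-[3,7-bis(benzyloxy)-5-hydroxy-4-oxo-4H-chromen-2-yl]-2-(4-hydroxy-3-methoxyphenyl)-2,3-dihydro-1-benzofuran-3-yl]carbonyl}bornane-10,2-sultam (2,3-trans), via p-quinone methide 8 (not isolated)
Conditions: Ag2O (2.5 equiv), 2 (3 equiv, excess recovered), CH2Cl2/acetone 4:1, 0 °C, dark, 7 added over 6 h; chromatography, then crystallisation to a single diastereomer
Reagents that add atoms: none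
Why: Proposed new method: Ag2O oxidises both phenols to phenoxyl radicals; the feruloyl radical carries its spin at C8 (α to the imide carbonyl) and the flavonol 3'-O radical, with 4'-O benzylated, only at O, C2' and C6', so C8–C2' radical–radical coupling and rearomatisation give quinone methide 8, whose 3'-OH adds 5-exo to C7 to close the thermodynamically favoured trans-dihydrobenzofuran (coupling at C6' or at oxygen cannot cyclise and gives separable open-chain by-products), while the sultam in its s-cis, C=O/SO2-anti rotamer exposes the C8 re face and so sets C3 (3R in the acyl series), the trans closure then setting C2 (2R); the closest known reactions are the Ag2O dehydrodimerisation of N-feruloyl bornane-10,2-sultam to the phenylcoumaran in about 80% ee after reduction, and the Ag2O cross-coupling of coniferyl alcohol with flavonoid phenols in silybin-type syntheses.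

**Step 4**
Reactants: 9 coupled acyl sultam
Product: 10 3,7-bis(benzyloxy)-2-[(2R,3S)-7-(benzyloxy)-2-(4-hydroxy-3-methoxyphenyl)-3-(hydroxymethyl)-2,3-dihydro-1-benzofuran-4-yl]-5-hydroxy-4H-chromen-4-one
Conditions: LiBH4 (5 equiv), THF, 0 °C → rt, 3 h; aq. NH4Cl; auxiliary 4 recovered
Reagents that add atoms: none
Why: Reductive cleavage of the N-acyl sultam by LiBH4 gives the primary alcohol and returns the auxiliary, while the flavonol carbonyl, a vinylogous ester further deactivated as its 5-O-lithium chelate, is not reduced (flavonols are inert to borohydride); C2 and C3 are untouched, the C3 descriptor changing from R to S only through CIP priorities.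

**Step 5**
Reactants: 10 tri-O-benzyl alcohol
Product: 11 2-[(2R,3S)-7-hydroxy-2-(4-hydroxy-3-methoxyphenyl)-3-(hydroxymethyl)-2,3-dihydro-1-benzofuran-4-yl]-3,5,7-trihydroxy-4H-chromen-4-one (target)
Conditions: H2 (1 atm), 10% Pd/C, EtOAc/MeOH 1:1, rt, 2 h, stopped at three equivalents of H2
Reagents that add atoms: none
Why: Hydrogenolysis of the three aryl/enol benzyl ethers on Pd/C is much faster than cleavage of the dihydrobenzofuran C2–O bond or reduction of the flavonol C2=C3 bond, so short exposure at 1 atm frees the phenols without touching either stereocenter.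

**Compound list**

1 | quercetin | O=c1c(O)c(-c2ccc(O)c(O)c2)oc2cc(O)cc(O)c12 | starting material
2 | 3,7-bis(benzyloxy)-2-[4-(benzyloxy)-3-hydroxyphenyl]-5-hydroxy-4H-chromen-4-one (3,7,4'-tri-O-benzylquercetin) | O=c1c(OCc2ccccc2)c(-c2ccc(OCc3ccccc3)c(O)c2)oc2cc(OCc3ccccc3)cc(O)c12 | intermediate
3 | (E)-4-acetoxy-3-methoxycinnamic acid (O-acetylferulic acid) | CC(=O)Oc1ccc(/C=C/C(=O)O)cc1OC | starting material
4 | (2R)-bornane-10,2-sultam, (1S)-(−)-2,10-camphorsultam, (3aS,6R,7aR) | N1[C@@H]2C[C@H]3CC[C@]2(CS1(=O)=O)C3(C)C | starting material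
5 | (E)-4-acetoxy-3-methoxycinnamoyl chloride | CC(=O)Oc1ccc(/C=C/C(Cl)=O)cc1OC | intermediate
6 | (2R)-N-[(E)-3-(4-acetoxy-3-methoxyphenyl)prop-2-enoyl]bornane-10,2-sultam | CC(=O)Oc1ccc(/C=C/C(=O)N2[C@@H]3C[C@H]4CC[C@]3(CS2(=O)=O)C4(C)C)cc1OC | intermediate
7 | (2R)-N-[(E)-3-(4-hydroxy-3-methoxyphenyl)prop-2-enoyl]bornane-10,2-sultam | COc1cc(/C=C/C(=O)N2[C@@H]3C[C@H]4CC[C@]3(CS2(=O)=O)C4(C)C)ccc1O | intermediate
8 | p-quinone methide: (2R)-N-{(2S)-2-[3-(benzyloxy)-6-[3,7-bis(benzyloxy)-5-hydroxy-4-oxo-4H-chromen-2-yl]-2-hydroxyphenyl]-3-(3-methoxy-4-oxocyclohexa-2,5-dien-1-ylidene)propanoyl}bornane-10,2-sultam | COC1=CC(=C[C@@H](c2c(O)c(OCc3ccccc3)ccc2-c2oc3cc(OCc4ccccc4)cc(O)c3c(=O)c2OCc2ccccc2)C(=O)N2[C@@H]3C[C@H]4CC[C@]3(CS2(=O)=O)C4(C)C)C=CC1=O | intermediate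
9 | (2R)-N-{[(2R,3R)-7-(benzyloxy)-4-[3,7-bis(benzyloxy)-5-hydroxy-4-oxo-4H-chromen-2-yl]-2-(4-hydroxy-3-methoxyphenyl)-2,3-dihydro-1-benzofuran-3-yl]carbonyl}bornane-10,2-sultam | COc1cc([C@@H]2Oc3c(OCc4ccccc4)ccc(-c4oc5cc(OCc6ccccc6)cc(O)c5c(=O)c4OCc4ccccc4)c3[C@H]2C(=O)N2[C@@H]3C[C@H]4CC[C@]3(CS2(=O)=O)C4(C)C)ccc1O | intermediate
10 | 3,7-bis(benzyloxy)-2-[(2R,3S)-7-(benzyloxy)-2-(4-hydroxy-3-methoxyphenyl)-3-(hydroxymethyl)-2,3-dihydro-1-benzofuran-4-yl]-5-hydroxy-4H-chromen-4-one | COc1cc([C@@H]2Oc3c(OCc4ccccc4)ccc(-c4oc5cc(OCc6ccccc6)cc(O)c5c(=O)c4OCc4ccccc4)c3[C@H]2CO)ccc1O | intermediate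
11 | 2-[(2R,3S)-7-hydroxy-2-(4-hydroxy-3-methoxyphenyl)-3-(hydroxymethyl)-2,3-dihydro-1-benzofuran-4-yl]-3,5,7-trihydroxy-4H-chromen-4-one (CNP0195987.1) | COc1cc([C@@H]2Oc3c(O)ccc(-c4oc5cc(O)cc(O)c5c(=O)c4O)c3[C@H]2CO)ccc1O | target

**Step count and risks**

Total steps: 5. Longest linear sequence: 4 steps (3 → 7 → 9 → 10 → 11; the quercetin branch 1 → 2 → 9 is equally long).

Most likely to fail, in order:

1. Step 3. The risks are homodimerisation of 7, C8 coupling to C6' or to oxygen instead of the congested C2', and weak facial control by the bulky sultam at that site. The fallback sets out from 2 and drops the auxiliary. Compound 2 (3 equiv) is coupled with commercial (E)-coniferyl alcohol using Ag2O in benzene/acetone, the classical flavonolignan conditions with the small, well-behaved coniferyl radical. This gives racemic trans product directly at the alcohol oxidation level, that is 10 together with its (2S,3R)-enantiomer ent-10 F1. The two are separated by preparative chiral SFC on an amylose tris(3,5-dimethylphenylcarbamate) phase. The route is rejoined at 10 and step 4 is not needed.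

2. Step 4. The risks are sluggish hydride attack on the hindered imide and competing reduction of the chromenone. The fallback sets out from 9 and separates cleavage from reduction. LiOH/H2O2 in THF/H2O at 0 °C hydrolyses the acyl sultam to (2R,3R)-7-(benzyloxy)-4-[3,7-bis(benzyloxy)-5-hydroxy-4-oxo-4H-chromen-2-yl]-2-(4-hydroxy-3-methoxyphenyl)-2,3-dihydro-1-benzofuran-3-carboxylic acid F2. BH3·SMe2 in THF (0 °C → rt) then reduces the carboxylic acid chemoselectively in the presence of the chelated chromenone. The route is rejoined at 10.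

3. Step 2. The risks are conjugate addition or aminolysis of the enoyl sultam by pyrrolidine and loss of the acetate during acylation. The fallback sets out from 4 and builds the enoyl unit by olefination, with no phenol protection. Compound 4 is N-acylated with bromoacetyl bromide (NaH, THF) to (2R)-N-(bromoacetyl)bornane-10,2-sultam F3. An Arbuzov reaction with P(OEt)3 (neat, 120 °C) gives (2R)-N-[(diethoxyphosphoryl)acetyl]bornane-10,2-sultam F4. Masamune–Roush Horner–Wadsworth–Emmons olefination of commercial vanillin (LiCl, DBU 2.2 equiv, MeCN, rt) gives the (E)-enoyl sultam. The route is rejoined at 7.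

**Further compounds**

F1 | step 3 | ent-10, 3,7-bis(benzyloxy)-2-[(2S,3R)-7-(benzyloxy)-2-(4-hydroxy-3-methoxyphenyl)-3-(hydroxymethyl)-2,3-dihydro-1-benzofuran-4-yl]-5-hydroxy-4H-chromen-4-one (formed 1:1 with 10) | COc1cc([C@H]2Oc3c(OCc4ccccc4)ccc(-c4oc5cc(OCc6ccccc6)cc(O)c5c(=O)c4OCc4ccccc4)c3[C@@H]2CO)ccc1O
F2 | step 4 | (2R,3R)-7-(benzyloxy)-4-[3,7-bis(benzyloxy)-5-hydroxy-4-oxo-4H-chromen-2-yl]-2-(4-hydroxy-3-methoxyphenyl)-2,3-dihydro-1-benzofuran-3-carboxylic acid | COc1cc([C@@H]2Oc3c(OCc4ccccc4)ccc(-c4oc5cc(OCc6ccccc6)cc(O)c5c(=O)c4OCc4ccccc4)c3[C@H]2C(=O)O)ccc1O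
F3 | step 2 | (2R)-N-(bromoacetyl)bornane-10,2-sultam | O=C(CBr)N1[C@@H]2C[C@H]3CC[C@]2(CS1(=O)=O)C3(C)C
F4 | step 2 | (2R)-N-[(diethoxyphosphoryl)acetyl]bornane-10,2-sultam | CCOP(=O)(OCC)CC(=O)N1[C@@H]2C[C@H]3CC[C@]2(CS1(=O)=O)C3(C)C
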